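The data were generated by integration for an exercise, noise included.

Which holds more at the end, target or isomer of the product, in cedar and in birch?

in all of them: electrophile 0.11 M
- Thursday's: nucleophile 2.5 equiv; free base 2 equiv; temperature 0 °C; run made earlier
- Monday's: nucleophile 4 equiv; free base 2 equiv; temperature 15 °C; run made earlier
- cedar: nucleophile 1.80 equiv; free base 2.00 equiv; temperature 5 °C; time 50 min
- birch: nucleophile 1.80 equiv; free base 2.00 equiv; temperature 25 °C; time 50 min

- Thursday's (time / min: target / %, electrophile / %, isomer of the product / %): 5.00: 14.2, 86.8, 0.2; 15.0: 32.7, 64.5, 2.9; 25.0: 43.3, 49.6, 7.5; 40.0: 50.1, 33.8, 16.1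
- Monday's (time / min: target / %, electrophile / %, isomer of the product / %): 2.00: 29.4, 67.9, 3.0; 5.00: 50.2, 39.2, 11.9; 10.0: 54.8, 16.5, 28.7; 25.0: 41.7, 1.4, 57.0

(scatter of a reading: 0.5 percentage points)

- which of these there is most of at the end, counted by the electrophile in it, cedar (target / isomer of the product / electrophile)
- which of these there is most of at the end, counted by the electrophile in it, birch (target / isomer of the product / electrophile)
- how much there is at the end of the one of these that leads, in percent of the electrophile charged: cedar
- how much there is at the end of the one of these that leads, in percent of the electrophile charged: birch

- the analysis behind the earlier runs scatters by 0.5 percentage points, standard deviation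
- steps under discussion: electrophile + nucleophile -> acid set free + target; target <-> isomer of the product; nucleophile + acid set free <-> protonated nucleophile; acid set free -> by-product carried off; acid set free + free base <-> salt of the base

Two times bear on it, and you can read both from the runs. Take electrophile loss as first order in [nucleophile], and the nucleophile as lost one for one with the electrophile. The integrated second-order law then gives a characteristic time of 30.9 min on Thursday's last reading and 4.78 min on Monday's third. Correct for the charges and take ln of the rate constant as linear in temperature. Cedar then gets 26.9 min and birch 4.19 min. This is the coupling life: one over the rate constant times the charged [nucleophile].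

The second time is the isomer life: mean target over the rate of isomer gain between two readings, with the way back ignored. It reads 81.5 min on Thursday and 13.4 min on Monday. Taking its ln as linear in temperature too, cedar gets 44.6 min and birch 4.03 min.

Isomer life over coupling life is 1.66 in cedar and 0.962 in birch. In cedar the law leaves 25.8% electrophile. Cedar's target, made about one coupling life in, has the remaining time to turn, with the way back ignored, so I expect 44.3% target there: kinetic control. The run in birch spans 12.4 isomer lives, more than the 1.12 in cedar, so I expect thermodynamic control in birch. Monday's last readings, at 15 °C, give a rough isomer share of 57.8%, and I carry that share over to birch.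

The forecast differs a little from these figures: target at 41% in cedar and isomer of the product at 61% in birch, where “the pair is equilibrated”.

Cedar ends with target leading at 40.5%, and birch with isomer of the product leading at 56.6%.

    electrophile + nucleophile → acid set free + target (k = 0.190 L mol⁻¹ min⁻¹, Ea = 61.0 kJ mol⁻¹)
    target ⇌ isomer of the product (K = 2.80, k = 0.0240 min⁻¹, Ea = 80.0 kJ mol⁻¹, ΔH = −26.0 kJ mol⁻¹)
    nucleophile + acid set free ⇌ protonated nucleophile, settled at all times (K = 60.0 L mol⁻¹, ΔH = −80.0 kJ mol⁻¹)
    acid set free → by-product carried off (k = 0.0160 min⁻¹, Ea = 76.0 kJ mol⁻¹)
    acid set free + free base ⇌ salt of the base, settled at all times (K = 1300 L mol⁻¹, ΔH = −50.0 kJ mol⁻¹)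
    (constants at 5 °C)

Birch ran 11.9 coupling lives and kept 0.352% electrophile. Its neighbour is charged at 0.028 M electrophile, with the same equivalents and time. There [nucleophile] falls with the charge, so the coupling life grows to 16.5 min, longer than birch's. The isomer life stays 4.03 min, shorter than that coupling life. The same law leaves 13.5% electrophile. The neighbour holds 15.3% electrophile, 37.2% target and 47.5% isomer of the product.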